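The numbers in the tables were computed for substances that don't exist; the scatter is artificial.

At the first reading, 0.417 h after the start, the eta flask, which is the flask asked about, holds isomer of the product (E) at 52.9 % and target (P, idle complex counted in it) at 27.1 %. At the last reading, 2.50 h, they stand at 52.9 % and 26.0 %.

| setting | eta | alpha | flask |
|---|---|---|---|
| substrate | 1.5 M | 1.5 M | 1.5 M |
| coupling partner | 1.58 M | 1.58 M | 1.58 M |
| free catalyst | 75 mM | 150 mM | 75 mM |
| second catalyst | 210 mM | 210 mM | 210 mM |
| remark | the very flask that is asked about, followed so far | run made earlier |  |
| time |  |  | 12 h |

- eta (time / h: isomer of the product / %, target / %): 0.417: 52.9, 27.1; 0.833: 52.8, 26.6; 1.33: 53.1, 26.5; 1.50: 53.0, 26.2; 2.00: 52.4, 26.5; 2.50: 52.9, 26.0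
- alpha (time / h: isomer of the product / %, target / %): 0.500: 58.7, 29.8; 1.50: 58.1, 29.7; 3.00: 57.9, 29.2; 5.00: 58.6, 29.4; 6.00: 58.7, 29.0; 8.00: 58.4, 29.8

(standard deviation of a reading: 0.5 percentage points)

- a species is counted by the substrate in it: one homo dimer counts as two
- amounts and yields of target count idle complex too
- steps that have been proposed: substrate + free catalyst -> free catalyst + intermediate; coupling partner + second catalyst + intermediate -> second catalyst + target; second catalyst + target <-> idle complex; target <-> isomer of the product; 2 substrate -> homo dimer

- ratio of isomer of the product to target at 10 s
- ratio of isomer of the product to target at 10 min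
- ratio of isomer of the product to target at 12 h

Substrate is the limiting reagent, charged at 1.5 M, less than the 1.58 M of coupling partner. Its balance, in percent of the charge and with "rest" for what stands as substrate, intermediate and homo dimer, reads:

E + P + rest = 100

In the eta flask, E + P reads 80.0 % at the first reading and 78.9 % at the last, a difference of the size of the scatter of such sums, so the readings show no growth of this pool. How the pool divides is taken here from the eta readings together:

Q = ΣE / ΣP = 2.00

Q is the plateau ratio, the isomer of the product over target once their pool has stopped growing. The alpha flask, with twice the free catalyst, reads 1.98. The reckoning here therefore commits to Q at 12 h. In the proposed steps, isomer of the product arises from target, so the ratio climbs from zero towards Q. Both 10 s and 10 min lie before the first reading, so the readings put no number on either.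

The forecast gives 0.3 at 10 s, 1.8 at 10 min and 2 at 12 h. Of the earliest value it says: “it is essentially unconstrained, so it is a wide guess”.

The flask gives 0.0306 at 10 s, 1.94 at 10 min and 2.00 at 12 h.

    substrate + free catalyst → free catalyst + intermediate (k = 0.196 /M/s)
    coupling partner + second catalyst + intermediate → second catalyst + target (k = 0.121 /M²/s)
    second catalyst + target ⇌ idle complex (K = 0.265 /M, k = 0.0123 /M/s)
    target ⇌ isomer of the product (K = 2.10, k = 0.00876 /s)
    2 substrate → homo dimer (k = 0.00280 /M/s)

In the asked flask, the forward half-life of free target going to isomer of the product, 1.3 min at 12.0 h, is longer than 10 s and shorter than 10 min. The ratio in that flask stands at 1.53 % of Q at the early time and 97.0 % of Q at the middle one. In the neighbour flask with 0.63 M of coupling partner and the same second catalyst, intermediate holds 37.1 % at 12 h, and Q times its target of 14.0 % gives 28.0 %, where its isomer of the product stands at 28.0 %.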